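## Structural features

The target is a 2,3-dihydro-1,4-benzodioxine in which ring A, a tetrasubstituted benzene, is fused through C4a and C8a to a dioxane ring made of O1, C2, C3 and O4. C2 carries ring B (4-hydroxy-3,5-dimethoxyphenyl) and C3 a methyl group, while ring A carries a methoxy group on C5, next to the O4-bearing C4a, and an (E)-prop-1-enyl group on C7, para to C4a. C2 and C3 are adjacent stereocentres, both R, which puts aryl and methyl trans and corresponds to a threo (1R,2R)-1-arylpropane-1,2-diol. The fragile parts are the electron-rich styrene (hydrogenation, electrophiles, strong acid), the free phenol of ring B, and the C2–O1 bond, which is benzylic to an electron-rich ring and can ionise under acid, although re-closure returns the more stable trans isomer. The real difficulty is the unsymmetrical pairing of the two ring oxygens: O4, on the methyl-bearing C3, must end next to the C5 methoxy group, and O1, on the aryl-bearing C2, next to the unsubstituted C8. The key step exploits the fact that C4a and C8a each carry exactly one dioxane oxygen, so that each can be the oxygen-bearing carbon of an alkynyl ether. Joining them (C4a–C8a) closes the dioxane ring, the two alkyne termini become C5 and C8, and a third alkyne supplies C6 and C7 of ring A.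

## Logic of the disconnections

22 ⇒ 21 (step 11). The bond cut is the acetal O–CH2 bond on the ring B phenol oxygen. The phenol has to be masked from step 1 to step 10 against an aryllithium, KH, alkyllithium and amide bases and the alkoxide of the palladium step, and the mask must also survive the fluoride of step 7. A silyl ether on ring B would not survive that fluoride, and an acid-labile silyl group on O4 could not be removed next to an alkynyl ether; the acetal solves both. The demand on the forward step is an acid mild enough to spare the propenyl group and the C2–O1 bond.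

21 ⇒ 20 (step 10). The C5–O bond of the ring A methyl ether is cut back to C5–Cl. An oxygen substituent cannot sit on an alkyne terminus through the ring-forming step, whereas chlorine can, comes directly from 9, and marks that terminus for regiocontrol. The forward step must couple an electron-rich, ortho-oxygenated aryl chloride with a methoxide source without touching the alkene.

20 ⇒ 18 + 19 (step 9). C4a–C8a, C5–C6 and C7–C8 are cut together. This dissolves ring A and the dioxane ring into an acyclic bis(alkynyl ether) whose tether O1–C2–C3–O4 already holds both stereocentres, and all six carbons of ring A then come from 9 (twice) and 19. The forward step needs a catalyst that works at room temperature, because secondary alkynyl ethers fragment on heating, and it needs 19 to enter with one orientation.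

18 ⇒ 15 + 9 (step 8). The O4–C4a bond is cut, removing the C4a≡C5–Cl unit from O4. The unit is introduced by adding the O4 alkoxide to 10, which 9 and base generate in the flask, and eliminating once. The forward step must stop at the chloroalkyne (no chlorine–lithium exchange) and must leave the C8 terminal alkyne on O1 intact.

15 ⇒ 14 ⇒ 8 + 9 (steps 7 and 6). The O–Si bond on O4 and then the O1–C8a bond are cut. O1 is served first because it is the free hydroxyl after the reduction; O4 stays silylated, which is what differentiates the two oxygens. Here too 9 reacts through 10, which is never isolated. The silyl group must not migrate to O1 under KH (hence triisopropylsilyl) and its removal by fluoride must leave ring B and the alkynyl ether alone.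

8 ⇒ 7 (step 5). The C–H bond at the future C2 is cut, reducing the problem to a ketone whose only stereocentre is the future C3. The forward step must deliver hydride with Felkin–Anh selectivity, which asks for a bulky, non-chelating group on the neighbouring oxygen and a bulky hydride.

7 ⇒ 2 + 5 (step 4, through 6). The bond between ring B and the carbonyl carbon (future C2) is cut, giving a convergent union of the ring B piece and the three-carbon piece. The addition must stop at the ketone and must not racemise the adjacent centre.

5 ⇒ 4 ⇒ 3 and 2 ⇒ 1 (steps 3, 2 and 1). Only functional groups change. The future C3 is taken from 3 with its configuration untouched, and 1 already has the ring B oxygenation pattern and the halogen in place.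

## Other disconnections considered

Alternative 1: The cut removes C2 as a carbene carbon (O1–C2 and C2–C3), leaving the racemic acetal methyl 7-methoxy-2-methyl-1,3-benzodioxole-5-carboxylate A1, in which C3 is the acetal carbon, and the diazo compound 4-(diazomethyl)-2,6-dimethoxyphenyl 4-methylbenzenesulfonate A2.
- Forward step: the Rh2(PTTL)4 antipode that gives the (2R,3R) product would transfer the arylcarbene to O1 of A1, and the oxonium ylide would undergo a Stevens [1,2]-shift of C3 to give the ring-expanded benzodioxane ester A3.
- In its favour: it is the most convergent plan, both aromatic pieces are joined in the ring-forming step, and carbene insertion into acetal C–O bonds is a known reaction type for cyclic acetals.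
- Against it here: A2 is a donor-only aryldiazomethane, prone to azine and stilbene formation. O1 and O4 of A1 differ only through the C5 methoxy group, so attack at O4 would give the constitutional isomer. The configuration of C3 in A1 is lost in the shift, which passes through an oxygen-stabilised radical or cation pair that is probably no longer bound to rhodium, so both the trans relationship and the absolute configuration would rest on a recombination the chiral carboxylates may not control. The ester must afterwards be turned into the propenyl group and the sulfonate removed.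
- Comparison: in step count and convergence this alternative is the better plan (roughly eight steps against eleven). In mechanism both plans ask for a step without direct precedent, but the chosen plan puts no stereochemical burden on that step, whereas here constitution, relative and absolute configuration are all decided in it. In structure, the chosen plan builds ring A, while this one only builds the dioxane ring.

Alternative 2: The cut is O4–C3 together with one C–H bond of the C3 methyl group, which leads back to the phenol 4-bromo-2-methoxy-6-{[(1S)-1-(3,5-dimethoxy-4-triisopropylsilyloxyphenyl)prop-2-en-1-yl]oxy}phenol A4, with a vinyl group where C3 and its methyl will be.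
- Forward step: Co(salen), an N-fluoro-2,4,6-trimethylpyridinium salt and PhSiH3 would generate a cobalt hydride that transfers a hydrogen atom to the terminal alkene carbon. The C3 radical would be oxidised and captured by the C4a hydroxyl (Mukaiyama-type hydroalkoxylation, six-membered closure) to give the 7-bromo benzodioxane A5.
- In its favour: conditions are mild and tolerate the aryl bromide and the silyl ether. The reaction type is established for phenol nucleophiles. A4 could come from an enantioselective allylic etherification ([Ir(cod)Cl]2 with a phosphoramidite), which would set C2. A Suzuki–Miyaura coupling and a desilylation would finish the synthesis.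
- Against it here: C3 would be set only by 1,2-induction from C2 in a radical-polar crossover. Trans is expected from a chair-like closure, but it is not assured. The electron-rich ring B on the neighbouring carbon invites a 1,2-aryl shift or loss of the aryloxy group from the C3 cation.
- Comparison: in step economy (about seven steps) and in closeness to precedent this alternative is the better plan. In tolerance of functional groups the two are equal. In stereochemical security the chosen plan is stronger, because C3 comes from the chiral pool and C2 from a well-understood 1,2-induction before any ring is closed.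

Alternative 3: The cut is O1–C8a, leading back to the bromo alcohol (1R,2R)-2-{2-bromo-6-methoxy-4-[(E)-prop-1-enyl]phenoxy}-1-[3,5-dimethoxy-4-(triisopropylsilyloxy)phenyl]propan-1-ol A6.
- Forward step: Pd(OAc)2 with a di-tert-butyl biarylphosphine and Cs2CO3 would add the C8a–Br bond to zerovalent palladium, exchange bromide for the C2 alkoxide and form O1–C8a by reductive elimination (intramolecular Buchwald–Hartwig etherification), giving the silyl ether of the target A7.
- In its favour: this reaction type is established for benzodioxanes from secondary alcohols and proceeds with retention. No stereocentre is touched. The propenyl group is already in place and A7 is one step from the target.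
- Against it here: β-hydride elimination from the secondary benzylic palladium alkoxide (ketone plus hydrodebromination) is the known side path. A6 needs a ring A bromophenol that already carries the propenyl group, an inversion at the future C3, and a Felkin reduction next to an aryloxy group, which is less secure than next to a bulky silyloxy group.
- Comparison: on precedent and on step count (about eight steps) this alternative is the better plan, and it is used below as the fallback for the key step. The chosen plan is preferred only for what it adds in structure and mechanism: ring A is assembled from three two-carbon units, so two rings and three C–C bonds arise in one stereochemically innocent step, and the C5 and C7 substituents can be varied through the chloride and the third alkyne.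

Key step: step 9

Assumption: 19 is purchased as the pure E isomer; it is a volatile liquid and is therefore handled as a cold solution and used in excess.

## Route

Step 1
Reactants: 1 4-bromo-2,6-dimethoxyphenol
Product: 2 5-bromo-1,3-dimethoxy-2-(methoxymethoxy)benzene
Conditions: NaH, MOMCl, THF/DMF, 0 °C to rt
Reagents that add atoms: chloromethyl methyl ether, COCCl
Why: Williamson-type O-alkylation of the phenoxide; the methoxymethyl acetal is inert to organolithiums, KH, amide bases, fluoride and the palladium step, and is removed last by mild acid.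

Step 2
Reactants: 3 methyl (R)-lactate
Product: 4 methyl (2R)-2-(triisopropylsilyloxy)propanoate
Conditions: i-Pr3SiCl, imidazole, DMF, rt
Reagents that add atoms: chlorotriisopropylsilane, CC(C)[Si](Cl)(C(C)C)C(C)C
Why: Standard silylation of a secondary alcohol without touching the stereocentre; the bulky, non-chelating triisopropylsilyl group is chosen because it directs the later reduction and migrates only slowly between neighbouring oxygens under KH.

Step 3
Reactants: 4 methyl (2R)-2-(triisopropylsilyloxy)propanoate
Product: 5 (2R)-N-methoxy-N-methyl-2-(triisopropylsilyloxy)propanamide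
Conditions: MeNH(OMe)·HCl, i-PrMgCl, THF, −20 to 0 °C
Reagents that add atoms: N,O-dimethylhydroxylamine hydrochloride, CNOC.Cl
Why: Aminolysis of the ester by the chloromagnesium amide (Weinreb amide formation); the mildly basic, cold conditions should not epimerise the α-silyloxy centre.

Step 4
Reactants: 2 5-bromo-1,3-dimethoxy-2-(methoxymethoxy)benzene; 5 (2R)-N-methoxy-N-methyl-2-(triisopropylsilyloxy)propanamide
Product: 7 (2R)-1-[3,5-dimethoxy-4-(methoxymethoxy)phenyl]-2-(triisopropylsilyloxy)propan-1-one, via aryllithium 6 (not isolated)
Conditions: 2, n-BuLi, THF, −78 °C; then 5, −78 to −20 °C; aq. NH4Cl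
Reagents that add atoms: none
Why: Bromine–lithium exchange is much faster than any ring deprotonation at −78 °C, and the Weinreb ketone synthesis stops cleanly at the ketone; the stereocentre is not enolised before the quench.

Step 5
Reactants: 7 (2R)-1-[3,5-dimethoxy-4-(methoxymethoxy)phenyl]-2-(triisopropylsilyloxy)propan-1-one
Product: 8 (1R,2R)-1-[3,5-dimethoxy-4-(methoxymethoxy)phenyl]-2-(triisopropylsilyloxy)propan-1-ol
Conditions: LiBH(s-Bu)3, THF, −78 °C; then NaOH, H2O2, 0 °C
Reagents that add atoms: none
Why: Felkin–Anh reduction: the bulky silyloxy group cannot chelate and lies anti to the incoming hydride, which passes the α-hydrogen and not the methyl group, so the (2R) centre should induce the new (1R) carbinol centre (threo, the future C2).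

Step 6
Reactants: 8 (1R,2R)-1-[3,5-dimethoxy-4-(methoxymethoxy)phenyl]-2-(triisopropylsilyloxy)propan-1-ol; 9 trichloroethylene
Product: 14 {[(1R,2R)-1-[3,5-dimethoxy-4-(methoxymethoxy)phenyl]-1-(ethynyloxy)propan-2-yl]oxy}triisopropylsilane, via dichloroacetylene 10 (not isolated), via O1 dichlorovinyl ether 11 (not isolated), via O1 chloroethynyl ether 12 (not isolated), via lithium acetylide 13 (not isolated)
Conditions: KH, THF, 0 °C; 9, −50 °C to rt; n-BuLi, −78 to −40 °C; MeOH, −78 °C
Reagents that add atoms: none
Why: The standard trichloroethylene route to alkynyl ethers: the potassium alkoxide adds anti to dichloroacetylene formed in the flask, n-BuLi then eliminates HCl and exchanges the remaining chlorine for lithium, and methanol protonates the acetylide. It is known for secondary benzylic alcohols, and the C–O stereocentres are not involved.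

Step 7
Reactants: 14 {[(1R,2R)-1-[3,5-dimethoxy-4-(methoxymethoxy)phenyl]-1-(ethynyloxy)propan-2-yl]oxy}triisopropylsilane
Product: 15 (1R,2R)-1-[3,5-dimethoxy-4-(methoxymethoxy)phenyl]-1-(ethynyloxy)propan-2-ol
Conditions: Bu4NF, THF, 0 °C to rt; pH 7 buffer
Reagents that add atoms: none
Why: Fluoride desilylation is basic and therefore compatible with the acid-sensitive alkynyl ether and with the ring B acetal; the cold, buffered work-up guards against addition of the new hydroxyl to the alkyne.

Step 8
Reactants: 15 (1R,2R)-1-[3,5-dimethoxy-4-(methoxymethoxy)phenyl]-1-(ethynyloxy)propan-2-ol; 9 trichloroethylene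
Product: 18 5-[(1R,2R)-2-(chloroethynyloxy)-1-(ethynyloxy)propyl]-1,3-dimethoxy-2-(methoxymethoxy)benzene, via O4 dichlorovinyl ether 16 (not isolated), via lithium acetylide 17 (not isolated)
Conditions: KH (1.1 equiv), THF, 0 °C; 9, −50 to 0 °C; LiN(i-Pr)2 (2.3 equiv), −78 °C; MeOH, −78 °C
Reagents that add atoms: none
Why: The O4 alkoxide adds to dichloroacetylene 10, which base and 9 form once more in the flask exactly as in step 6, and an E1cb-type dehydrochlorination follows with an amide base, which cannot exchange chlorine for lithium and so should stop at the chloroalkyne (the first stage of the usual alkynyl ether synthesis). The terminal alkyne on O1 is only deprotonated and is restored by the cold quench, and 18 is chromatographed quickly on deactivated silica and used at once.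

Step 9
Reactants: 18 5-[(1R,2R)-2-(chloroethynyloxy)-1-(ethynyloxy)propyl]-1,3-dimethoxy-2-(methoxymethoxy)benzene; 19 (E)-pent-3-en-1-yne
Product: 20 (2R,3R)-5-chloro-2-[3,5-dimethoxy-4-(methoxymethoxy)phenyl]-3-methyl-7-[(E)-prop-1-enyl]-2,3-dihydro-1,4-benzodioxine
Conditions: Cp*RuCl(cod) (10 mol %), 19 (5 equiv), ClCH2CH2Cl, rt, slow addition of 18
Reagents that add atoms: none
Why: Proposed new method: Cp*RuCl(cod) should lose cyclooctadiene, bind both alkynyl ether alkynes of 18 and couple them oxidatively (divalent to formally tetravalent ruthenium) to a ruthenacyclopentadiene whose new C4a–C8a bond closes the dioxane ring as a six-membered ring fused to the metallacycle, the O1–C2–C3–O4 tether making this the normal 1,7-diyne mode. The alkyne of 19 should then insert at the Ru–C8 end, and reductive elimination should form C5–C6 and C7–C8, closing ring A by cycloaromatisation and releasing the Cp*RuCl fragment. The closest known reaction type is the room-temperature Cp*RuCl(cod) cyclotrimerisation of tethered 1,6- and 1,7-diynes, haloalkyne termini included, with terminal alkynes, together with the RhCl(PPh3)3 cyclotrimerisation of heteroatom-substituted diynes; a tether built from two alkynyl ether oxygens has not been shown. No stereocentre is formed; C2 and C3 sit on the tether, take part in no bond change and keep the (R,R) configuration set in steps 2 to 5. The selectivity needed is regiochemical: propenyl must end on C7, and the chlorine on C5 should secure this by making the C8 end of the ruthenacycle the less hindered one, so that 19 enters there with its substituted carbon bonded to C8 and its CH carbon later bonded to C5, the meta orientation usual for this catalyst. Chemoselectivity for the alkyne of 19 over its alkene should follow from the stronger binding of alkynes, and slow addition of 18 to an excess of 19 should suppress self-trimerisation of 18. Room temperature is essential because both secondary alkynyl ethers would fragment to ketenes on heating.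

Step 10
Reactants: 20 (2R,3R)-5-chloro-2-[3,5-dimethoxy-4-(methoxymethoxy)phenyl]-3-methyl-7-[(E)-prop-1-enyl]-2,3-dihydro-1,4-benzodioxine
Product: 21 (2R,3R)-2-[3,5-dimethoxy-4-(methoxymethoxy)phenyl]-5-methoxy-3-methyl-7-[(E)-prop-1-enyl]-2,3-dihydro-1,4-benzodioxine
Conditions: Pd(OAc)2, tBuBrettPhos, NaOt-Bu, MeOH, 1,4-dioxane, 60 °C
Reagents that add atoms: methanol, CO
Why: Buchwald–Hartwig C–O coupling of an aryl chloride with methanol; the bulky biarylphosphine favours C–O reductive elimination over β-hydride loss from the palladium methoxide, and the acetal, the benzylic ether and the conjugated E alkene are inert to alkoxide at this temperature.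

Step 11
Reactants: 21 (2R,3R)-2-[3,5-dimethoxy-4-(methoxymethoxy)phenyl]-5-methoxy-3-methyl-7-[(E)-prop-1-enyl]-2,3-dihydro-1,4-benzodioxine
Product: 22 4-[(2R,3R)-5-methoxy-3-methyl-7-[(E)-prop-1-enyl]-2,3-dihydro-1,4-benzodioxin-2-yl]-2,6-dimethoxyphenol
Conditions: HCl, MeOH/THF, rt
Reagents that add atoms: none
Why: Acid-catalysed transacetalisation removes the crowded phenolic methoxymethyl group under conditions that should leave the propenyl group alone; C3 cannot epimerise, and any ionisation at the benzylic C2 would re-close to the same, more stable trans isomer.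

## Compound list

1 | 4-bromo-2,6-dimethoxyphenol | COc1cc(Br)cc(OC)c1O | starting material
2 | 5-bromo-1,3-dimethoxy-2-(methoxymethoxy)benzene | COCOc1c(OC)cc(Br)cc1OC | intermediate
3 | methyl (R)-lactate, methyl (2R)-2-hydroxypropanoate | C[C@@H](O)C(=O)OC | starting material
4 | methyl (2R)-2-(triisopropylsilyloxy)propanoate | C[C@@H](O[Si](C(C)C)(C(C)C)C(C)C)C(=O)OC | intermediate
5 | (2R)-N-methoxy-N-methyl-2-(triisopropylsilyloxy)propanamide | C[C@@H](O[Si](C(C)C)(C(C)C)C(C)C)C(=O)N(C)OC | intermediate
6 | [3,5-dimethoxy-4-(methoxymethoxy)phenyl]lithium (formed in the flask) | [Li]c1cc(OC)c(OCOC)c(OC)c1 | intermediate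
7 | (2R)-1-[3,5-dimethoxy-4-(methoxymethoxy)phenyl]-2-(triisopropylsilyloxy)propan-1-one | C[C@@H](O[Si](C(C)C)(C(C)C)C(C)C)C(=O)c1cc(OC)c(OCOC)c(OC)c1 | intermediate
8 | (1R,2R)-1-[3,5-dimethoxy-4-(methoxymethoxy)phenyl]-2-(triisopropylsilyloxy)propan-1-ol | O[C@H](c1cc(OC)c(OCOC)c(OC)c1)[C@@H](C)O[Si](C(C)C)(C(C)C)C(C)C | intermediate
9 | trichloroethylene | ClC=C(Cl)Cl | starting material
10 | dichloroacetylene (formed in the flask from 9 in step 6; the same species arises again from 9 in step 8) | ClC#CCl | intermediate
11 | {[(1R,2R)-1-[(E)-1,2-dichloroethenyloxy]-1-[3,5-dimethoxy-4-(methoxymethoxy)phenyl]propan-2-yl]oxy}triisopropylsilane (formed in the flask) | Cl/C=C(/Cl)O[C@H](c1cc(OC)c(OCOC)c(OC)c1)[C@@H](C)O[Si](C(C)C)(C(C)C)C(C)C | intermediate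
12 | {[(1R,2R)-1-(chloroethynyloxy)-1-[3,5-dimethoxy-4-(methoxymethoxy)phenyl]propan-2-yl]oxy}triisopropylsilane (formed in the flask) | ClC#CO[C@H](c1cc(OC)c(OCOC)c(OC)c1)[C@@H](C)O[Si](C(C)C)(C(C)C)C(C)C | intermediate
13 | lithium acetylide of 14 (formed in the flask) | [Li]C#CO[C@H](c1cc(OC)c(OCOC)c(OC)c1)[C@@H](C)O[Si](C(C)C)(C(C)C)C(C)C | intermediate
14 | {[(1R,2R)-1-[3,5-dimethoxy-4-(methoxymethoxy)phenyl]-1-(ethynyloxy)propan-2-yl]oxy}triisopropylsilane | C#CO[C@H](c1cc(OC)c(OCOC)c(OC)c1)[C@@H](C)O[Si](C(C)C)(C(C)C)C(C)C | intermediate
15 | (1R,2R)-1-[3,5-dimethoxy-4-(methoxymethoxy)phenyl]-1-(ethynyloxy)propan-2-ol | C#CO[C@H](c1cc(OC)c(OCOC)c(OC)c1)[C@@H](C)O | intermediate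
16 | 5-[(1R,2R)-2-[(E)-1,2-dichloroethenyloxy]-1-(ethynyloxy)propyl]-1,3-dimethoxy-2-(methoxymethoxy)benzene (formed in the flask) | C#CO[C@H](c1cc(OC)c(OCOC)c(OC)c1)[C@@H](C)O/C(Cl)=C\Cl | intermediate
17 | lithium acetylide of 18 (formed in the flask) | [Li]C#CO[C@H](c1cc(OC)c(OCOC)c(OC)c1)[C@@H](C)OC#CCl | intermediate
18 | 5-[(1R,2R)-2-(chloroethynyloxy)-1-(ethynyloxy)propyl]-1,3-dimethoxy-2-(methoxymethoxy)benzene | C#CO[C@H](c1cc(OC)c(OCOC)c(OC)c1)[C@@H](C)OC#CCl | intermediate
19 | (E)-pent-3-en-1-yne | C/C=C/C#C | starting material
20 | (2R,3R)-5-chloro-2-[3,5-dimethoxy-4-(methoxymethoxy)phenyl]-3-methyl-7-[(E)-prop-1-enyl]-2,3-dihydro-1,4-benzodioxine | C/C=C/c1cc(Cl)c2c(c1)O[C@H](c1cc(OC)c(OCOC)c(OC)c1)[C@@H](C)O2 | intermediate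
21 | (2R,3R)-2-[3,5-dimethoxy-4-(methoxymethoxy)phenyl]-5-methoxy-3-methyl-7-[(E)-prop-1-enyl]-2,3-dihydro-1,4-benzodioxine | C/C=C/c1cc(OC)c2c(c1)O[C@H](c1cc(OC)c(OCOC)c(OC)c1)[C@@H](C)O2 | intermediate
22 | 4-[(2R,3R)-5-methoxy-3-methyl-7-[(E)-prop-1-enyl]-2,3-dihydro-1,4-benzodioxin-2-yl]-2,6-dimethoxyphenol | C/C=C/c1cc(OC)c2c(c1)O[C@H](c1cc(OC)c(O)c(OC)c1)[C@@H](C)O2 | target

## Step count and least certain steps

Total: 11 steps. Longest linear sequence: 10 steps (steps 2 to 11, from 3 to 22); step 1 is a one-step branch.

Step 9 (key step). The most likely failures are: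
- diversion of the catalyst by the terminal alkynyl ether into an alkoxy-vinylidene or carbene complex that no longer turns over;
- self-oligomerisation of 18;
- erosion of the regioselectivity of alkyne insertion, because chlorine may not differentiate the two termini strongly enough;
- thermal fragmentation of the alkynyl ethers before the catalyst acts.

The fallback uses only known chemistry, sets out from 2 and returns at 21. 5-Bromovanillin and ethyl (S)-lactate are joined under Mitsunobu conditions (PPh3, diisopropyl azodicarboxylate, THF), which inverts the lactate carbon and gives ethyl (2R)-2-(2-bromo-4-formyl-6-methoxyphenoxy)propanoate F1. Takai–Utimoto ethylidenation (CH3CHI2, CrCl2, THF) should give ethyl (2R)-2-{2-bromo-6-methoxy-4-[(E)-prop-1-enyl]phenoxy}propanoate F2, and aminolysis (MeNH(OMe)·HCl, i-PrMgCl) gives (2R)-2-{2-bromo-6-methoxy-4-[(E)-prop-1-enyl]phenoxy}-N-methoxy-N-methylpropanamide F3. Compound 2 is converted with magnesium into [3,5-dimethoxy-4-(methoxymethoxy)phenyl]magnesium bromide F4, which adds once to F3 to give (2R)-2-{2-bromo-6-methoxy-4-[(E)-prop-1-enyl]phenoxy}-1-[3,5-dimethoxy-4-(methoxymethoxy)phenyl]propan-1-one F5. Reduction with LiBH(s-Bu)3 under polar Felkin–Anh control should give (1R,2R)-2-{2-bromo-6-methoxy-4-[(E)-prop-1-enyl]phenoxy}-1-[3,5-dimethoxy-4-(methoxymethoxy)phenyl]propan-1-ol F6. Intramolecular Buchwald–Hartwig etherification (Pd(OAc)2, 2-(di-tert-butylphosphino)-1,1'-binaphthyl, Cs2CO3, toluene, 80 °C) then closes O1–C8a with retention and gives 21, from which step 11 is unchanged.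

Step 8. The likely failures are:
- addition of the C8 acetylide (formed by proton transfer) to dichloroacetylene 10 during the KH stage;
- migration of chlorine between the two alkyne termini by chlorine–lithium exchange between the acetylide and the chloroalkyne of 17;
- decomposition of the chloroalkynyl ether on isolation.

The fallback removes the acetylide from the flask; it sets out from 15 and returns at 18. Compound 15 is deprotonated twice (n-BuLi, 2.1 equiv, THF, −78 °C) and silylated with Me3SiCl to give trimethyl{[(1R,2R)-1-[3,5-dimethoxy-4-(methoxymethoxy)phenyl]-2-(trimethylsilyloxy)propoxy]ethynyl}silane F7. Brief K2CO3/MeOH at 0 °C should cleave the far more labile O–Si bond first and give (1R,2R)-1-[3,5-dimethoxy-4-(methoxymethoxy)phenyl]-1-[(trimethylsilyl)ethynyloxy]propan-2-ol F8. KH and 9 give {[(1R,2R)-2-[(E)-1,2-dichloroethenyloxy]-1-[3,5-dimethoxy-4-(methoxymethoxy)phenyl]propoxy]ethynyl}trimethylsilane F9. LiN(i-Pr)2 (1.2 equiv, −78 °C) gives {[(1R,2R)-2-(chloroethynyloxy)-1-[3,5-dimethoxy-4-(methoxymethoxy)phenyl]propoxy]ethynyl}trimethylsilane F10, and Bu4NF at −78 °C removes the C-silyl cap to return 18.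

Step 10. The likely failure is slow oxidative addition into the electron-rich, ortho-oxygenated C5–Cl bond, so that β-hydride elimination from the palladium methoxide and hydrodechlorination take over. The fallback replaces direct C–O coupling by C–B formation and oxidation; it sets out from 20 and returns at 21. Miyaura borylation (Pd2(dba)3, XPhos, B2pin2, KOAc, 1,4-dioxane, 100 °C) gives 2-[(2R,3R)-2-[3,5-dimethoxy-4-(methoxymethoxy)phenyl]-3-methyl-7-[(E)-prop-1-enyl]-2,3-dihydro-1,4-benzodioxin-5-yl]-4,4,5,5-tetramethyl-1,3,2-dioxaborolane F11. Oxidation with NaBO3·4H2O in THF/water gives (2R,3R)-2-[3,5-dimethoxy-4-(methoxymethoxy)phenyl]-3-methyl-7-[(E)-prop-1-enyl]-2,3-dihydro-1,4-benzodioxin-5-ol F12, and methylation (MeI, K2CO3, acetone) gives 21.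

Step 5. The likely failure is insufficient facial selectivity, because the electron-rich aryl ketone reacts slowly and may need warming, which lowers substrate control. The fallback changes the source of stereocontrol from the substrate to a catalyst; it sets out from 7 and returns at 8 without new compounds. Transfer hydrogenation with RuCl(p-cymene)[(S,S)-TsDPEN] and HCO2H/Et3N is expected, by analogy with acetophenone, to deliver hydride to the face that gives the (1R) carbinol, in the same sense as the Felkin preference.

Further compounds

F1 | step 9 | ethyl (2R)-2-(2-bromo-4-formyl-6-methoxyphenoxy)propanoate | CCOC(=O)[C@@H](C)Oc1c(Br)cc(C=O)cc1OC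
F2 | step 9 | ethyl (2R)-2-{2-bromo-6-methoxy-4-[(E)-prop-1-enyl]phenoxy}propanoate | CCOC(=O)[C@@H](C)Oc1c(Br)cc(/C=C/C)cc1OC
F3 | step 9 | (2R)-2-{2-bromo-6-methoxy-4-[(E)-prop-1-enyl]phenoxy}-N-methoxy-N-methylpropanamide | CON(C)C(=O)[C@@H](C)Oc1c(Br)cc(/C=C/C)cc1OC
F4 | step 9 | [3,5-dimethoxy-4-(methoxymethoxy)phenyl]magnesium bromide | Br[Mg]c1cc(OC)c(OCOC)c(OC)c1
F5 | step 9 | (2R)-2-{2-bromo-6-methoxy-4-[(E)-prop-1-enyl]phenoxy}-1-[3,5-dimethoxy-4-(methoxymethoxy)phenyl]propan-1-one | C[C@@H](Oc1c(Br)cc(/C=C/C)cc1OC)C(=O)c1cc(OC)c(OCOC)c(OC)c1
F6 | step 9 | (1R,2R)-2-{2-bromo-6-methoxy-4-[(E)-prop-1-enyl]phenoxy}-1-[3,5-dimethoxy-4-(methoxymethoxy)phenyl]propan-1-ol | O[C@H](c1cc(OC)c(OCOC)c(OC)c1)[C@@H](C)Oc1c(Br)cc(/C=C/C)cc1OC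
F7 | step 8 | trimethyl{[(1R,2R)-1-[3,5-dimethoxy-4-(methoxymethoxy)phenyl]-2-(trimethylsilyloxy)propoxy]ethynyl}silane | C[Si](C)(C)C#CO[C@H](c1cc(OC)c(OCOC)c(OC)c1)[C@@H](C)O[Si](C)(C)C
F8 | step 8 | (1R,2R)-1-[3,5-dimethoxy-4-(methoxymethoxy)phenyl]-1-[(trimethylsilyl)ethynyloxy]propan-2-ol | C[Si](C)(C)C#CO[C@H](c1cc(OC)c(OCOC)c(OC)c1)[C@@H](C)O
F9 | step 8 | {[(1R,2R)-2-[(E)-1,2-dichloroethenyloxy]-1-[3,5-dimethoxy-4-(methoxymethoxy)phenyl]propoxy]ethynyl}trimethylsilane | C[Si](C)(C)C#CO[C@H](c1cc(OC)c(OCOC)c(OC)c1)[C@@H](C)O/C(Cl)=C\Cl
F10 | step 8 | {[(1R,2R)-2-(chloroethynyloxy)-1-[3,5-dimethoxy-4-(methoxymethoxy)phenyl]propoxy]ethynyl}trimethylsilane | C[Si](C)(C)C#CO[C@H](c1cc(OC)c(OCOC)c(OC)c1)[C@@H](C)OC#CCl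
F11 | step 10 | 2-[(2R,3R)-2-[3,5-dimethoxy-4-(methoxymethoxy)phenyl]-3-methyl-7-[(E)-prop-1-enyl]-2,3-dihydro-1,4-benzodioxin-5-yl]-4,4,5,5-tetramethyl-1,3,2-dioxaborolane | C/C=C/c1cc(B3OC(C)(C)C(C)(C)O3)c2c(c1)O[C@H](c1cc(OC)c(OCOC)c(OC)c1)[C@@H](C)O2
F12 | step 10 | (2R,3R)-2-[3,5-dimethoxy-4-(methoxymethoxy)phenyl]-3-methyl-7-[(E)-prop-1-enyl]-2,3-dihydro-1,4-benzodioxin-5-ol | C/C=C/c1cc(O)c2c(c1)O[C@H](c1cc(OC)c(OCOC)c(OC)c1)[C@@H](C)O2
F0 | step 5 | none | none
A1 | alternative 1 | methyl 7-methoxy-2-methyl-1,3-benzodioxole-5-carboxylate (racemic) | COC(=O)c1cc(OC)c2OC(C)Oc2c1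
A2 | alternative 1 | 4-(diazomethyl)-2,6-dimethoxyphenyl 4-methylbenzenesulfonate | Cc1ccc(cc1)S(=O)(=O)Oc1c(OC)cc(C=[N+]=[N-])cc1OC
A3 | alternative 1 | methyl (2R,3R)-2-[3,5-dimethoxy-4-(4-methylbenzenesulfonyloxy)phenyl]-5-methoxy-3-methyl-2,3-dihydro-1,4-benzodioxine-7-carboxylate | COC(=O)c1cc(OC)c2c(c1)O[C@H](c1cc(OC)c(OS(=O)(=O)c3ccc(C)cc3)c(OC)c1)[C@@H](C)O2
A4 | alternative 2 | 4-bromo-2-methoxy-6-{[(1S)-1-(3,5-dimethoxy-4-triisopropylsilyloxyphenyl)prop-2-en-1-yl]oxy}phenol | Oc1c(OC)cc(Br)cc1O[C@H](c1cc(OC)c(O[Si](C(C)C)(C(C)C)C(C)C)c(OC)c1)C=C
A5 | alternative 2 | (2R,3R)-7-bromo-2-[3,5-dimethoxy-4-(triisopropylsilyloxy)phenyl]-5-methoxy-3-methyl-2,3-dihydro-1,4-benzodioxine | Brc1cc(OC)c2c(c1)O[C@H](c1cc(OC)c(O[Si](C(C)C)(C(C)C)C(C)C)c(OC)c1)[C@@H](C)O2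
A6 | alternative 3 | (1R,2R)-2-{2-bromo-6-methoxy-4-[(E)-prop-1-enyl]phenoxy}-1-[3,5-dimethoxy-4-(triisopropylsilyloxy)phenyl]propan-1-ol | O[C@H](c1cc(OC)c(O[Si](C(C)C)(C(C)C)C(C)C)c(OC)c1)[C@@H](C)Oc1c(Br)cc(/C=C/C)cc1OC
A7 | alternative 3 | (2R,3R)-2-[3,5-dimethoxy-4-(triisopropylsilyloxy)phenyl]-5-methoxy-3-methyl-7-[(E)-prop-1-enyl]-2,3-dihydro-1,4-benzodioxine | C/C=C/c1cc(OC)c2c(c1)O[C@H](c1cc(OC)c(O[Si](C(C)C)(C(C)C)C(C)C)c(OC)c1)[C@@H](C)O2
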